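A direct plan would buy ring A as the ketone A1, 1-(2,6-dihydroxy-4-methoxyphenyl)ethanone, mono-benzylate it to A2, condense A2 with the aldehyde A3, which is O-benzylvanillin, to the chalcone A4, close ring C with alkaline hydrogen peroxide (Algar–Flynn–Oyamada) to the 5,4'-di-O-benzyl flavonol A5, sulfate O-3 to A6 and hydrogenolyse both benzyl ethers.
Its weakest step would be the peroxide ring closure of A4: it would have to make ring C and the C3–O bond at once, and a 6'-alkoxy group on a 2'-hydroxychalcone is the classic case in which this reaction closes the five-membered ring instead, to the aurone A7.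
The second weak step would be the mono-benzylation of A1: it would desymmetrise two equivalent phenols with one equivalent of halide, and the benzyl group it puts on O-5 would be carried from the first step to the last, build nothing, and be the very 6'-substituent that misdirects the ring closure, whereas the benzyl group that A3 brings in on O-4' would at least be needed to keep the sulfation on O-3.

**Retrosynthetic overview**

Ring A (C4a, C5–OH, C6–H, C7–OMe, C8–H, C8a–O1) is an O-methylated triketide, so it would be made from 4-methoxy-6-methyl-2-pyrone rather than bought as an arene: the methyl carbon becomes C4a, C4–OMe becomes C7–OMe, and C2 and C6 become the oxygen-bearing carbons C5 and C8a.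
Key disconnections: C4a–C5 (Claisen closure that turns the pyrone into ring A, a copy of the chalcone synthase cyclisation), O1–C2 (oxa-Michael closure of ring C in the same flask), and C4–C4a (acylation of the pyrone methyl anion by an α-oxygenated cinnamate that already holds O-3, C2 and ring B).
Ring order: ring B bought, ring A built in the key step, ring C closed straight after it; dehydrogenation, sulfation of O-3 and one hydrogenolysis finish the route.
O-3 comes in with the cinnamate, so no peroxide ring closure is needed; the two ortho oxygens of ring A are formed free and equivalent, so ring A needs neither desymmetrisation nor a protecting group.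

Key step: step 3

Assumption: the free hydrogen sulfate drawn is taken as the target form; it would be carried as its triethylammonium salt and set free only in the last operation.

**Route**

Step 1
Reactants: 1 4-(benzyloxy)-3-methoxybenzaldehyde (O-benzylvanillin); 2 methyl 2-(methoxymethoxy)acetate
Product: 5 methyl (2Z)-3-[4-(benzyloxy)-3-methoxyphenyl]-2-(methoxymethoxy)prop-2-enoate, via β-hydroxy ester 3 (not isolated), via β-mesyloxy ester 4 (not isolated)
Conditions: LiN(SiMe3)2 (1.1 equiv), THF, −78 °C; MsCl (1.2 equiv), −78 to 0 °C; DBU (2.5 equiv), 0 °C to rt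
Reagents that add atoms: none
Why: Lithium ester-enolate aldol addition to the non-enolisable aldehyde, O-mesylation of the aldolate and base-induced elimination (E1cB, or E1 through the p-alkoxybenzyl cation) should give the conjugated α-alkoxy cinnamate with the thermodynamic (Z) geometry; the two transient stereocentres of 3 and 4 are lost and the alkene geometry is not carried into the target.

Step 2
Reactants: 6 4-methoxy-6-methyl-2H-pyran-2-one; 5 methyl (2Z)-3-[4-(benzyloxy)-3-methoxyphenyl]-2-(methoxymethoxy)prop-2-enoate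
Product: 7 6-{(3Z)-4-[4-(benzyloxy)-3-methoxyphenyl]-3-(methoxymethoxy)-2-oxobut-3-en-1-yl}-4-methoxy-2H-pyran-2-one
Conditions: 6 (2.2 equiv), LiN(iPr)2 (2.2 equiv), THF, −78 °C; then 5 (1.0 equiv), −78 to −30 °C; AcOH quench
Reagents that add atoms: none
Why: Lateral lithiation of the pyrone 6-methyl group followed by Claisen-type acyl substitution on the ester: the β-carbon of 5 carries two donors (the aryl group and the enol-ether oxygen on the neighbouring carbon), so 1,2-attack at the ester should win over conjugate addition, and the second equivalent of the pyrone anion takes up the acidic proton of the new β-keto pyrone.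

Step 3
Reactants: 7 6-{(3Z)-4-[4-(benzyloxy)-3-methoxyphenyl]-3-(methoxymethoxy)-2-oxobut-3-en-1-yl}-4-methoxy-2H-pyran-2-one
Product: 10 rac-(2R,3R)-2-[4-(benzyloxy)-3-methoxyphenyl]-5-hydroxy-7-methoxy-3-(methoxymethoxy)-2,3-dihydro-4H-chromen-4-one (racemic trans-flavanone), via open-chain triketide ester 8 (not isolated), via chalcone 9 (not isolated)
Conditions: Mg(OMe)2 (4 equiv), MeOH, reflux; then AcOH to pH 6, NaOAc, 50 °C
Reagents that add atoms: none
Why: Methoxide opens the lactone of 7 to the magnesium-chelated diketonate 8, whose central carbon (the old pyrone methyl, C4a) attacks the ester carbon (the old pyrone C2, which becomes C5) in a 6-exo-trig Claisen (Dieckmann-type) closure; loss of methoxide and enolisation give ring A as chalcone 9, with C7–OMe fixed by the enol ether and two free, equivalent ortho phenols. The closest known reaction type is the magnesium methoxide conversion of 6-(2-oxoalkyl)-4-oxy-2-pyrones and of 3,5,7-triketo esters into acylphloroglucinols, the laboratory copy of the chalcone synthase cyclisation. On buffering, either ortho phenol closes ring C by a 6-endo-trig oxa-Michael addition to the enone, favoured by relief of the twisted 2,6-disubstituted aryl ketone. C2 and C3 are formed as a racemate; the 2,3-trans relation is set by thermodynamic control (reversible Michael addition, epimerisable C3 next to the ketone), and both centres are erased in step 4. The selectivity needed is Claisen closure over the aldol mode (ester α-carbon onto the acyl ketone, which would give a resorcylate ester) and over methanolysis of the acyl group. Chelation of the diketonate by the magnesium ion keeps the two ketones as the nucleophilic unit and the ester as the only electrophile, and the methyl enol ether takes the third carbonyl out of play.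

Step 4
Reactants: 10 rac-(2R,3R)-2-[4-(benzyloxy)-3-methoxyphenyl]-5-hydroxy-7-methoxy-3-(methoxymethoxy)-2,3-dihydro-4H-chromen-4-one
Product: 12 2-[4-(benzyloxy)-3-methoxyphenyl]-3,5-dihydroxy-7-methoxy-4H-chromen-4-one (4'-O-benzylrhamnazin), via 3-(methoxymethoxy)flavone 11 (not isolated)
Conditions: I2 (0.2 equiv), DMSO, 110 °C; then 2 M aq HCl, 60 °C
Reagents that add atoms: none
Why: Iodine/DMSO dehydrogenation of a flavanone (enolisation toward C3, α-iodination, ionisation of the α-iodo ether and loss of H-2, with DMSO reoxidising HI) should give chromone 11 and aqueous acid then hydrolyses the enol methoxymethyl acetal; should the acetal be lost first, the resulting α-ketol should be oxidised to the same flavonol because ring C is already closed, while the aryl benzyl ether and the chelated 5-OH stay untouched and the two stereocentres of 10 disappear.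

Step 5
Reactants: 12 2-[4-(benzyloxy)-3-methoxyphenyl]-3,5-dihydroxy-7-methoxy-4H-chromen-4-one
Product: 13 triethylammonium 2-[4-(benzyloxy)-3-methoxyphenyl]-5-hydroxy-7-methoxy-4-oxo-4H-chromen-3-yl sulfate
Conditions: SO3·NEt3 (3 equiv), NEt3 (1 equiv), DMF, 40 °C
Reagents that add atoms: sulfur trioxide–triethylamine complex, CC[N+](CC)(CC)S(=O)(=O)[O-]
Why: O-sulfation with a sulfur trioxide–amine complex: the 5-OH is locked in a strong six-membered hydrogen bond to the C4 carbonyl and O-4' is benzylated, so SO3 transfer should occur at the enolic 3-OH only, and the monoester is obtained as its ammonium salt without contact with acid.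

Step 6
Reactants: 13 triethylammonium 2-[4-(benzyloxy)-3-methoxyphenyl]-5-hydroxy-7-methoxy-4-oxo-4H-chromen-3-yl sulfate
Product: 15 rhamnazin 3-O-sulfate (5-hydroxy-2-(4-hydroxy-3-methoxyphenyl)-7-methoxy-4-oxo-4H-chromen-3-yl hydrogen sulfate), via triethylammonium salt 14 (not isolated)
Conditions: H2 (1 atm), 10% Pd/C, MeOH–THF, rt; then sulfonic acid cation-exchange resin (H+ form), MeOH–H2O, 0 °C, freeze-drying
Reagents that add atoms: none
Why: Catalytic hydrogenolysis of the single benzyl aryl ether, to which the sulfate monoester anion and the chromone C2=C3 bond are inert at 1 atm, followed by a short, cold proton exchange and immediate freeze-drying to set free the hydrogen sulfate form; no stereocentre is present.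

**Compound list**

1 | 4-(benzyloxy)-3-methoxybenzaldehyde | COc1cc(C=O)ccc1OCc1ccccc1 | starting material
2 | methyl 2-(methoxymethoxy)acetate | COCOCC(=O)OC | starting material
3 | methyl 3-[4-(benzyloxy)-3-methoxyphenyl]-3-hydroxy-2-(methoxymethoxy)propanoate (racemic diastereomer mixture, formed as its lithium alkoxide) | COCOC(C(=O)OC)C(O)c1ccc(OCc2ccccc2)c(OC)c1 | intermediate
4 | methyl 3-[4-(benzyloxy)-3-methoxyphenyl]-2-(methoxymethoxy)-3-[(methylsulfonyl)oxy]propanoate (racemic diastereomer mixture) | COCOC(C(=O)OC)C(OS(C)(=O)=O)c1ccc(OCc2ccccc2)c(OC)c1 | intermediate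
5 | methyl (2Z)-3-[4-(benzyloxy)-3-methoxyphenyl]-2-(methoxymethoxy)prop-2-enoate | COCO/C(C(=O)OC)=C\c1ccc(OCc2ccccc2)c(OC)c1 | intermediate
6 | 4-methoxy-6-methyl-2H-pyran-2-one | Cc1cc(OC)cc(=O)o1 | starting material
7 | 6-{(3Z)-4-[4-(benzyloxy)-3-methoxyphenyl]-3-(methoxymethoxy)-2-oxobut-3-en-1-yl}-4-methoxy-2H-pyran-2-one | COCO/C(C(=O)Cc1cc(OC)cc(=O)o1)=C\c1ccc(OCc2ccccc2)c(OC)c1 | intermediate
8 | methyl (2E,8Z)-9-[4-(benzyloxy)-3-methoxyphenyl]-3-methoxy-8-(methoxymethoxy)-5,7-dioxonona-2,8-dienoate (as its magnesium diketonate) | COC(=O)/C=C(/OC)CC(=O)CC(=O)/C(OCOC)=C/c1ccc(OCc2ccccc2)c(OC)c1 | intermediate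
9 | (2Z)-3-[4-(benzyloxy)-3-methoxyphenyl]-1-(2,6-dihydroxy-4-methoxyphenyl)-2-(methoxymethoxy)prop-2-en-1-one | COc1cc(O)c(C(=O)/C(OCOC)=C/c2ccc(OCc3ccccc3)c(OC)c2)c(O)c1 | intermediate
10 | rac-(2R,3R)-2-[4-(benzyloxy)-3-methoxyphenyl]-5-hydroxy-7-methoxy-3-(methoxymethoxy)-2,3-dihydro-4H-chromen-4-one (trans, racemic, one enantiomer drawn) | COc1cc(ccc1OCc1ccccc1)[C@@H]1[C@H](C(=O)c2c(O)cc(OC)cc2O1)OCOC | intermediate
11 | 2-[4-(benzyloxy)-3-methoxyphenyl]-5-hydroxy-7-methoxy-3-(methoxymethoxy)-4H-chromen-4-one | COCOc1c(-c2ccc(OCc3ccccc3)c(OC)c2)oc2cc(OC)cc(O)c2c1=O | intermediate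
12 | 2-[4-(benzyloxy)-3-methoxyphenyl]-3,5-dihydroxy-7-methoxy-4H-chromen-4-one | COc1cc(O)c2c(=O)c(O)c(-c3ccc(OCc4ccccc4)c(OC)c3)oc2c1 | intermediate
13 | triethylammonium 2-[4-(benzyloxy)-3-methoxyphenyl]-5-hydroxy-7-methoxy-4-oxo-4H-chromen-3-yl sulfate | COc1cc(O)c2c(=O)c(OS(=O)(=O)[O-])c(-c3ccc(OCc4ccccc4)c(OC)c3)oc2c1.CC[NH+](CC)CC | intermediate
14 | triethylammonium 5-hydroxy-2-(4-hydroxy-3-methoxyphenyl)-7-methoxy-4-oxo-4H-chromen-3-yl sulfate | COc1cc(O)c2c(=O)c(OS(=O)(=O)[O-])c(-c3ccc(O)c(OC)c3)oc2c1.CC[NH+](CC)CC | intermediate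
15 | rhamnazin 3-O-sulfate | COc1cc(O)c2c(=O)c(OS(=O)(=O)O)c(-c3ccc(O)c(OC)c3)oc2c1 | target

**Step count and risks**

Total step count: 6. Longest linear sequence: 6 steps (1 → 5 → 7 → 10 → 12 → 13 → 15); pyrone 6 enters at step 2.

The three steps most likely to fail:

First, step 3 (the key step). The opened triketide may close in the aldol sense, or lose its acyl group by methanolysis, before the Claisen closure, so that ring A does not form with the side chain in place. The fallback takes ring A from the bought ketone A1 and adds O-3 last. From 1, KOH-mediated Claisen–Schmidt condensation with A1 would give the 2',6'-dihydroxy-4'-methoxychalcone F1. Iodine in DMSO would close and dehydrogenate it to the 5-hydroxy-7-methoxyflavone F2. Dimethyldioxirane would epoxidise the C2=C3 bond to the 2,3-epoxyflavanone F3, and a trace of acid would open F3 to flavonol 12, where the route is rejoined.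

Second, step 2. The pyrone anion may add to the β-carbon of the cinnamate, or be quenched by proton transfer, so that the acyl substitution stalls. The fallback attaches ring B only after ring A is made. From 6, the same lithiation followed by acylation with the saturated ester 2 would give the pyrone ketone 4-methoxy-6-[3-(methoxymethoxy)-2-oxopropyl]-2H-pyran-2-one F4. Mg(OMe)2 in methanol would turn it into the ketone 1-(2,6-dihydroxy-4-methoxyphenyl)-2-(methoxymethoxy)ethan-1-one F5. Claisen–Schmidt condensation of F5 with 1 would then give chalcone 9, which closes to 10, where the route is rejoined.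

Third, step 4. Enolisation toward the oxygen-bearing C3 may be slow, and the electron-rich rings may be iodinated while the dehydrogenation lags. The fallback reverses the order and oxidises a different bond. From 10, dilute aqueous HCl in THF would first remove the acetal to give the trans-dihydroflavonol F6. Oxidation of its α-ketol with Cu(OAc)2 in pyridine under air (the classical α-ketol to 1,2-diketone oxidation) would give, after tautomerisation, flavonol 12, where the route is rejoined.

Further compounds
F1 | step 3 | (2E)-3-[4-(benzyloxy)-3-methoxyphenyl]-1-(2,6-dihydroxy-4-methoxyphenyl)prop-2-en-1-one | COc1cc(O)c(C(=O)/C=C/c2ccc(OCc3ccccc3)c(OC)c2)c(O)c1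
F2 | step 3 | 2-[4-(benzyloxy)-3-methoxyphenyl]-5-hydroxy-7-methoxy-4H-chromen-4-one | COc1cc(O)c2c(=O)cc(-c3ccc(OCc4ccccc4)c(OC)c3)oc2c1
F3 | step 3 | 1a-[4-(benzyloxy)-3-methoxyphenyl]-6-hydroxy-4-methoxy-1a,7a-dihydro-7H-oxireno[2,3-b]chromen-7-one (racemic, cis-fused, one enantiomer drawn) | COc1cc(O)c2C(=O)[C@@H]3[C@](c4ccc(OCc5ccccc5)c(OC)c4)(Oc2c1)O3
F4 | step 2 | 4-methoxy-6-[3-(methoxymethoxy)-2-oxopropyl]-2H-pyran-2-one | COCOCC(=O)Cc1cc(OC)cc(=O)o1
F5 | step 2 | 1-(2,6-dihydroxy-4-methoxyphenyl)-2-(methoxymethoxy)ethan-1-one | COCOCC(=O)c1c(O)cc(OC)cc1O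
F6 | step 4 | rac-(2R,3R)-2-[4-(benzyloxy)-3-methoxyphenyl]-3,5-dihydroxy-7-methoxy-2,3-dihydro-4H-chromen-4-one (trans, racemic, one enantiomer drawn) | COc1cc(ccc1OCc1ccccc1)[C@@H]1[C@H](C(=O)c2c(O)cc(OC)cc2O1)O
A1 | direct plan | 1-(2,6-dihydroxy-4-methoxyphenyl)ethan-1-one | CC(=O)c1c(O)cc(OC)cc1O
A2 | direct plan | 1-[2-(benzyloxy)-6-hydroxy-4-methoxyphenyl]ethan-1-one | CC(=O)c1c(O)cc(OC)cc1OCc1ccccc1
A3 | direct plan | 4-(benzyloxy)-3-methoxybenzaldehyde | COc1cc(C=O)ccc1OCc1ccccc1
A4 | direct plan | (E)-1-[2-(benzyloxy)-6-hydroxy-4-methoxyphenyl]-3-[4-(benzyloxy)-3-methoxyphenyl]prop-2-en-1-one | COc1cc(O)c(C(=O)/C=C/c2ccc(OCc3ccccc3)c(OC)c2)c(OCc2ccccc2)c1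
A5 | direct plan | 5-(benzyloxy)-2-[4-(benzyloxy)-3-methoxyphenyl]-3-hydroxy-7-methoxy-4H-chromen-4-one | COc1cc(OCc2ccccc2)c2c(=O)c(O)c(-c3ccc(OCc4ccccc4)c(OC)c3)oc2c1
A6 | direct plan | 5-(benzyloxy)-2-[4-(benzyloxy)-3-methoxyphenyl]-7-methoxy-4-oxo-4H-chromen-3-yl hydrogen sulfate | COc1cc(OCc2ccccc2)c2c(=O)c(OS(=O)(=O)O)c(-c3ccc(OCc4ccccc4)c(OC)c3)oc2c1
A7 | direct plan | (2Z)-4-(benzyloxy)-2-[4-(benzyloxy)-3-methoxybenzylidene]-6-methoxy-1-benzofuran-3(2H)-one | COc1cc(OCc2ccccc2)c2C(=O)/C(=C/c3ccc(OCc4ccccc4)c(OC)c3)Oc2c1
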